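Per litre of starting volume, gamma and zeta each receive 0.50 M of free monomer and 2.0 mM of initiator; they differ in time. We count with the charge ratio n, free monomer charged over initiator charged, here 250. Each initiator gives two radicals, and two that join make one chain, so if we take nearly every radical as joined, each initiator spent counts as one chain. The average length L (the number-average degree of polymerisation) is then n times the share of monomer in chains over the share of initiator spent.

| flask | free monomer | protic impurity | initiator | remark | time |
|---|---|---|---|---|---|
| winter | 0.50 M (fed, over 50 s) | 0.50 M | 1.3 mM | run made earlier; the fed solution adds 0.20 times the starting volume |  |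
| midnight | 0.50 M (fed, over 50 s) | 0.50 M | 3 mM | run made earlier; the fed solution adds 0.20 times the starting volume |  |
| noon | 0.50 M (fed, over 50 s) | 0.75 M | 2 mM | run made earlier; the fed solution adds 0.20 times the starting volume |  |
| gamma | 0.50 M (fed, over 50 s) | 0.500 M | 2.0 mM | the fed solution adds 0.20 times the starting volume | 12 min |
| zeta | 0.50 M (fed, over 50 s) | 0.500 M | 2.0 mM | the fed solution adds 0.20 times the starting volume | 40 min |

| run | time / min | monomer in chains / % | free monomer / % |
|---|---|---|---|
| winter | 4.00 | 51.7 | 40.9 |
| winter | 8.00 | 69.8 | 20.7 |
| winter | 10.0 | 73.2 | 15.6 |
| winter | 15.0 | 78.8 | 9.7 |
| midnight | 1.00 | 20.5 | 78.3 |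
| midnight | 2.50 | 51.6 | 44.6 |
| midnight | 6.00 | 77.8 | 15.7 |
| midnight | 15.0 | 89.2 | 3.1 |
| noon | 1.00 | 17.4 | 80.9 |
| noon | 2.50 | 44.0 | 50.1 |
| noon | 6.00 | 68.4 | 19.7 |
| noon | 15.0 | 80.5 | 4.5 |

(scatter of a reading: 0.5 percentage points)

- amounts are per litre of the starting volume; all of the dose is in the solution fed
- the average divides the monomer in chains by the number of chains, living and dead together; two radicals that join make one chain
- steps thought possible: free monomer + growing radical -> monomer in chains + growing radical; initiator -> 2 initiating radical; free monomer + initiating radical -> growing radical + monomer in chains; protic impurity + free monomer -> quenched substrate; 2 growing radical -> dead chain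
- the earlier runs do not show the number of chains; that part of a forecast is a guess

- which of the two ends with the longer chains by the average number of monomer units in a chain (living and dead chains, two that joined counted as one) ("neither" if they lie within 10 %) (gamma / zeta / neither)
- average number of monomer units in a chain (living and dead chains, two that joined counted as one) at the end, gamma
- average number of monomer units in a chain (living and dead chains, two that joined counted as one) at the end, zeta

Our estimate starts from the initiator charge of 2.0 mM, which lies between winter's 1.3 mM and midnight's 3 mM. At 15.0 min those runs read 78.8 % and 89.2 % in chains, on average 84.0 %. If we take the initiator as wholly spent, that share of readings gives L of 210. We expect about this in zeta, and somewhat above it in gamma if some initiator is left at 12 min.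

The forecast says neither, with 230 for gamma and 220 for zeta, on the ground that “chains ≈ initiator decomposed”. Both numbers lie above our reckoning.

The flasks give neither: 227 for gamma and 216 for zeta.

    free monomer + growing radical → monomer in chains + growing radical, rate k1*[growing radical]*[free monomer] (k = 10000 /M/s)
    initiator → 2 initiating radical (k = 0.00330 /s)
    free monomer + initiating radical → growing radical + monomer in chains (k = 3.20 × 10⁵ /M/s)
    protic impurity + free monomer → quenched substrate (k = 0.00120 /M/s)
    2 growing radical → dead chain (k = 1.80 × 10⁷ /M/s)

The forecast holds. The computed gamma length has moved by 10 % at an initiator charge of 1.78 mM or 2.27 mM, all else held. In gamma at 12.0 min, n with 82.2 % in chains and 90.7 % of the initiator spent gives 227.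

A neighbour like zeta, with 5.0 × 10⁻⁴ M of initiator, has n of 1000. With 68.1 % in chains and >99.9 % of the initiator spent, n gives 681. The computed length is 681.

The runs were generated by integration for an exercise; scatter was added.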